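**Plan**
- Retrosynthesis: ring C of the upper (robinetinidol) unit is cut at O1–C2 and C4a–C4 in one stroke, giving resorcinol (ring A) and an epoxy carbinol. The C4–C8 bond to ring D is then cut, giving 8-lithiated benzylated gallocatechin and a 3-aryl epoxy aldehyde (C2–C3–C4 plus ring B).
- Forward: the C2–C3–C4 piece with ring B is made as an epoxy aldehyde and joined to C8 of ring D of benzylated (+)-gallocatechin (rings D, F and E are bought). Ring A is then attached and ring C closed in the same flask, and global hydrogenolysis finishes the route.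
- Enabling feature: C4 is benzylic to ring D, whose O7 and O1 (ortho) and O5 (para) stabilise a C4 cation. Ring A has no 5-oxygen, so it is plain resorcinol, whose C4 is its most nucleophilic carbon and carries the future O1 as an ortho OH. C2 is benzylic to ring B, so the epoxide opens there.
- Stereochemistry: the lower unit comes from (+)-gallocatechin. C3 is set by Sharpless asymmetric epoxidation, C2 follows by inversion at the epoxide, and C4 by substrate control at the cation.

Key step: step 9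

Assumption: (+)-gallocatechin (2R,3S) is taken as a purchasable natural product; the two epimers at the carbinol carbon of 12 are carried together, because that centre becomes planar in step 9.

**Step 1**
Reactants: 1 3,4,5-tris(benzyloxy)benzaldehyde; 2 triethyl phosphonoacetate
Product: 3 ethyl (E)-3-[3,4,5-tris(benzyloxy)phenyl]prop-2-enoate
Conditions: NaH, THF, 0 °C → rt
Reagents that add atoms: none
Why: Horner–Wadsworth–Emmons olefination of an aromatic aldehyde with a stabilised phosphonate should give the (E)-cinnamate.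

**Step 2**
Reactants: 3 ethyl (E)-3-[3,4,5-tris(benzyloxy)phenyl]prop-2-enoate
Product: 4 (E)-3-[3,4,5-tris(benzyloxy)phenyl]prop-2-en-1-ol
Conditions: i-Bu2AlH (2.3 equiv), CH2Cl2, −78 → 0 °C; aq. potassium sodium tartrate
Reagents that add atoms: none
Why: 1,2-reduction of the conjugated ester by i-Bu2AlH should give the allylic alcohol without touching the alkene or the benzyl ethers.

**Step 3**
Reactants: 4 (E)-3-[3,4,5-tris(benzyloxy)phenyl]prop-2-en-1-ol
Product: 5 [(2S,3S)-3-[3,4,5-tris(benzyloxy)phenyl]oxiran-2-yl]methanol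
Conditions: Ti(OiPr)4 (10 mol%), L-(+)-diethyl tartrate (12 mol%), t-BuOOH, 4 Å sieves, CH2Cl2, −20 °C
Reagents that add atoms: tert-butyl hydroperoxide, CC(C)(C)OO
Why: Sharpless asymmetric epoxidation of an (E)-allylic alcohol with the L-(+)-tartrate should give the (2S,3S)-epoxide, which fixes the future C3 and, in latent form, C2.

**Step 4**
Reactants: 5 [(2S,3S)-3-[3,4,5-tris(benzyloxy)phenyl]oxiran-2-yl]methanol
Product: 6 (2R,3S)-3-[3,4,5-tris(benzyloxy)phenyl]oxirane-2-carbaldehyde
Conditions: Dess–Martin periodinane, pyridine, CH2Cl2, 0 °C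
Reagents that add atoms: none
Why: Buffered Dess–Martin oxidation should give the epoxy aldehyde; the α-carbon is an epoxide carbon and cannot epimerise (the descriptor changes by priority only).

**Step 5**
Reactants: 7 (+)-gallocatechin
Product: 8 (2R,3S)-5,7-bis(benzyloxy)-2-[3,4,5-tris(benzyloxy)phenyl]chroman-3-ol
Conditions: BnBr (5.5 equiv), K2CO3, DMF, argon, 0 °C → rt
Reagents that add atoms: benzyl bromide, BrCc1ccccc1
Why: Williamson etherification with a carbonate base should benzylate the five phenols and leave the aliphatic 3-OH free.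

**Step 6**
Reactants: 8 (2R,3S)-5,7-bis(benzyloxy)-2-[3,4,5-tris(benzyloxy)phenyl]chroman-3-ol
Product: 9 (2R,3S)-5,7-bis(benzyloxy)-8-bromo-2-[3,4,5-tris(benzyloxy)phenyl]chroman-3-ol
Conditions: NBS (1.05 equiv), CH2Cl2, −78 °C → rt
Reagents that add atoms: N-bromosuccinimide, O=C1CCC(=O)N1Br
Why: Electrophilic aromatic bromination should occur at C8 of ring D (ortho to O7 and O1, para to O5), the established site for benzylated flavan-3-ols; ring E is less activated.

**Step 7**
Reactants: 9 (2R,3S)-5,7-bis(benzyloxy)-8-bromo-2-[3,4,5-tris(benzyloxy)phenyl]chroman-3-ol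
Product: 10 (2R,3S)-3,5,7-tris(benzyloxy)-8-bromo-2-[3,4,5-tris(benzyloxy)phenyl]chromane
Conditions: NaH, BnBr, DMF, 0 °C → rt
Reagents that add atoms: benzyl bromide, BrCc1ccccc1
Why: Williamson benzylation of the secondary alkoxide should cap the 3-OH so that no acidic proton remains for step 8 and all protecting groups fall in one final hydrogenolysis.

**Step 8**
Reactants: 10 (2R,3S)-3,5,7-tris(benzyloxy)-8-bromo-2-[3,4,5-tris(benzyloxy)phenyl]chromane; 6 (2R,3S)-3-[3,4,5-tris(benzyloxy)phenyl]oxirane-2-carbaldehyde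
Product: 12 epoxy carbinol (both epimers at the carbinol carbon), via aryllithium 11 (not isolated)
Conditions: t-BuLi (2.1 equiv), THF, −78 °C; then 6 (1.3 equiv), −78 °C; sat. aq. NH4Cl at −78 °C
Reagents that add atoms: none
Why: Bromine–lithium exchange followed by 1,2-addition of the aryllithium to the aldehyde, which at −78 °C should be much faster than attack on the epoxide; the new carbinol centre need not be controlled.

**Step 9**
Reactants: 12 epoxy carbinol (both epimers at the carbinol carbon); 13 resorcinol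
Product: 16 nona-O-benzyl robinetinidol-(4α,8)-gallocatechin, via benzylic cation 14 (not isolated), via epoxy phenol 15 (not isolated)
Conditions: 13 (10 equiv), camphorsulfonic acid (10 mol%), CH2Cl2/(CF3)2CHOH 4:1, −40 → 0 °C, then rt
Reagents that add atoms: none
Why: Proposed new method: a dehydrative Friedel–Crafts alkylation merged with an epoxide-opening etherification, i.e. a formal [3+3] annulation of a phenol (C,O-bis-nucleophile) with an α,β-epoxy benzylic alcohol (1,3-bis-electrophile); acid ionises the C4–OH of 12 to cation 14, which ring D stabilises (O7 and O1 ortho, O5 para), resorcinol attacks through its C4 to give 15, and the ortho OH then opens the epoxide at benzylic C2. The closest known reactions are the acid- or fluoroalcohol-promoted benzylation of phenols with electron-rich benzylic alcohols and the acid-catalysed cyclisation of 2-(2-hydroxybenzyl)-3-aryloxiranes to 2,3-trans-flavan-3-ols. Ring C closes by 6-endo-tet opening of the epoxide with inversion, preferred over 5-exo attack at C3 because C2 is benzylic to ring B. C3 keeps the configuration from step 3, C2 results from anti opening of the trans-epoxide (2,3-trans, 2R), and C4 should be set when the arene enters the cation anti to the acid-bound epoxide C3–O bond in the conformer that holds H3 in the cation plane beside the ortho oxygens of ring D (A(1,3) strain), giving the 3,4-trans (4α) relation. The step needs ionisation at C4 before the epoxide opens (ring D donates far more than ring B), C- over O-alkylation, and capture by resorcinol and not by product 16; the soft stabilised cation and the tenfold excess of 13 should secure these.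

**Step 10**
Reactants: 16 nona-O-benzyl robinetinidol-(4α,8)-gallocatechin
Product: 17 robinetinidol-(4α,8)-gallocatechin
Conditions: H2 (1 atm), Pd(OH)2/C, THF/MeOH/H2O, rt; filtration and lyophilisation under argon
Reagents that add atoms: none
Why: Catalytic hydrogenolysis should cleave all nine benzyl ethers under neutral conditions, which leave the chroman C–O bonds, the interflavanyl bond and all stereocentres untouched.

**Compound list**
1 | 3,4,5-tris(benzyloxy)benzaldehyde | O=Cc1cc(OCc2ccccc2)c(OCc2ccccc2)c(OCc2ccccc2)c1 | starting material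
2 | triethyl phosphonoacetate | CCOC(=O)CP(=O)(OCC)OCC | starting material
3 | ethyl (E)-3-[3,4,5-tris(benzyloxy)phenyl]prop-2-enoate | CCOC(=O)/C=C/c1cc(OCc2ccccc2)c(OCc2ccccc2)c(OCc2ccccc2)c1 | intermediate
4 | (E)-3-[3,4,5-tris(benzyloxy)phenyl]prop-2-en-1-ol | OC/C=C/c1cc(OCc2ccccc2)c(OCc2ccccc2)c(OCc2ccccc2)c1 | intermediate
5 | [(2S,3S)-3-[3,4,5-tris(benzyloxy)phenyl]oxiran-2-yl]methanol | OC[C@@H]1O[C@H]1c1cc(OCc2ccccc2)c(OCc2ccccc2)c(OCc2ccccc2)c1 | intermediate
6 | (2R,3S)-3-[3,4,5-tris(benzyloxy)phenyl]oxirane-2-carbaldehyde | O=C[C@@H]1O[C@H]1c1cc(OCc2ccccc2)c(OCc2ccccc2)c(OCc2ccccc2)c1 | intermediate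
7 | (+)-gallocatechin, (2R,3S)-2-(3,4,5-trihydroxyphenyl)chromane-3,5,7-triol | c1c(O)cc(O)c2c1O[C@H](c1cc(O)c(O)c(O)c1)[C@@H](O)C2 | starting material
8 | (2R,3S)-5,7-bis(benzyloxy)-2-[3,4,5-tris(benzyloxy)phenyl]chroman-3-ol | c1c(OCc3ccccc3)cc(OCc3ccccc3)c2c1O[C@H](c1cc(OCc3ccccc3)c(OCc3ccccc3)c(OCc3ccccc3)c1)[C@@H](O)C2 | intermediate
9 | (2R,3S)-5,7-bis(benzyloxy)-8-bromo-2-[3,4,5-tris(benzyloxy)phenyl]chroman-3-ol | Brc1c(OCc3ccccc3)cc(OCc3ccccc3)c2c1O[C@H](c1cc(OCc3ccccc3)c(OCc3ccccc3)c(OCc3ccccc3)c1)[C@@H](O)C2 | intermediate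
10 | (2R,3S)-3,5,7-tris(benzyloxy)-8-bromo-2-[3,4,5-tris(benzyloxy)phenyl]chromane | Brc1c(OCc3ccccc3)cc(OCc3ccccc3)c2c1O[C@H](c1cc(OCc3ccccc3)c(OCc3ccccc3)c(OCc3ccccc3)c1)[C@@H](OCc3ccccc3)C2 | intermediate
11 | aryllithium: 8-lithio derivative of 10 | [Li]c1c(OCc3ccccc3)cc(OCc3ccccc3)c2c1O[C@H](c1cc(OCc3ccccc3)c(OCc3ccccc3)c(OCc3ccccc3)c1)[C@@H](OCc3ccccc3)C2 | intermediate (not isolated)
12 | epoxy carbinol: [(2S,3S)-3-[3,4,5-tris(benzyloxy)phenyl]oxiran-2-yl][(2R,3S)-3,5,7-tris(benzyloxy)-2-[3,4,5-tris(benzyloxy)phenyl]chroman-8-yl]methanol, both carbinol epimers | OC([C@@H]1O[C@H]1c1cc(OCc3ccccc3)c(OCc3ccccc3)c(OCc3ccccc3)c1)c1c(OCc3ccccc3)cc(OCc3ccccc3)c2c1O[C@H](c1cc(OCc3ccccc3)c(OCc3ccccc3)c(OCc3ccccc3)c1)[C@@H](OCc3ccccc3)C2 | intermediate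
13 | resorcinol (benzene-1,3-diol) | Oc1cccc(O)c1 | starting material
14 | benzylic cation: C4 cation of 12 after loss of the carbinol OH, stabilised by ring D | [CH+]([C@@H]1O[C@H]1c1cc(OCc3ccccc3)c(OCc3ccccc3)c(OCc3ccccc3)c1)c1c(OCc3ccccc3)cc(OCc3ccccc3)c2c1O[C@H](c1cc(OCc3ccccc3)c(OCc3ccccc3)c(OCc3ccccc3)c1)[C@@H](OCc3ccccc3)C2 | intermediate (not isolated)
15 | epoxy phenol: 4-[(S)-[(2S,3S)-3-[3,4,5-tris(benzyloxy)phenyl]oxiran-2-yl][(2R,3S)-3,5,7-tris(benzyloxy)-2-[3,4,5-tris(benzyloxy)phenyl]chroman-8-yl]methyl]benzene-1,3-diol | Oc1ccc(c(O)c1)[C@@H](c1c(OCc3ccccc3)cc(OCc3ccccc3)c2c1O[C@H](c1cc(OCc3ccccc3)c(OCc3ccccc3)c(OCc3ccccc3)c1)[C@@H](OCc3ccccc3)C2)[C@@H]1O[C@H]1c1cc(OCc3ccccc3)c(OCc3ccccc3)c(OCc3ccccc3)c1 | intermediate (not isolated)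
16 | nona-O-benzyl robinetinidol-(4α,8)-gallocatechin: (2R,3S,4S)-2-[3,4,5-tris(benzyloxy)phenyl]-4-[(2R,3S)-3,5,7-tris(benzyloxy)-2-[3,4,5-tris(benzyloxy)phenyl]chroman-8-yl]chromane-3,7-diol | Oc1ccc2c(c1)O[C@H](c1cc(OCc3ccccc3)c(OCc3ccccc3)c(OCc3ccccc3)c1)[C@@H](O)[C@@H]2c1c(OCc3ccccc3)cc(OCc3ccccc3)c2c1O[C@H](c1cc(OCc3ccccc3)c(OCc3ccccc3)c(OCc3ccccc3)c1)[C@@H](OCc3ccccc3)C2 | intermediate
17 | robinetinidol-(4α,8)-gallocatechin | Oc1ccc2c(c1)O[C@H](c1cc(O)c(O)c(O)c1)[C@@H](O)[C@@H]2c1c(O)cc(O)c2c1O[C@H](c1cc(O)c(O)c(O)c1)[C@@H](O)C2 | target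

**Totals:** 10 steps; longest linear sequence 7 steps (steps 1–4, 8, 9, 10).

**Steps most likely to fail**

1. Step 9 (bears the label). What may go wrong: poor facial selectivity at the C4 cation, which would give the 3,4-cis (4β) epimer; opening of the epoxide before C4 ionises, leading to rearrangement or to arylation at C2 and the constitutional isomer; and further alkylation of the product to oligomers. Fallback with known chemistry, setting out from 7 and coming back at 17: commercial (+)-dihydrorobinetin F1 is reduced with NaBH4 in ethanol at 0 °C to the flavan-3,4-diol leucorobinetinidin F2. F2 is then condensed with an excess of 7 in 0.1 M aqueous HCl/dioxane at rt. This is the classical acid-catalysed flavan-3,4-diol/flavan-3-ol condensation, in which ring A stabilises the cyclic C4 cation and C8 of 7 should enter mainly trans to the 3-OH. The 4→6 regioisomer and the 4β epimer would be removed on Sephadex LH-20 to leave 17.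

2. Step 8. What may go wrong: loss of the sensitive epoxy aldehyde to the strongly basic aryllithium, attack on the epoxide, or Payne-type migration of the epoxide at the lithium alkoxide stage. Fallback, setting out from 4 and 10 and coming back at 12, joins the fragments before the epoxide exists. Alcohol 4 is oxidised with MnO2 (CH2Cl2) to (E)-3-[3,4,5-tris(benzyloxy)phenyl]prop-2-enal F3. Aryllithium 11 (from 10 as in step 8) is added to F3 at −78 °C to give the diaryl allylic alcohol F4. MnO2 oxidation gives the chalcone F5. Juliá–Colonna epoxidation (poly-L-leucine, urea–H2O2, DBU, THF) should give the (2R,3S)-epoxy ketone F6. NaBH4 (MeOH/THF, 0 °C) then reduces F6 to 12.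

3. Step 5. What may go wrong: oxidative degradation of the pyrogallol ring under base and air, C-benzylation of ring D, and epimerisation at C2 through ring opening. Fallback, setting out from 7 and coming back at 10, never exposes the free polyphenol to base. Acetylation of 7 (Ac2O, pyridine) gives gallocatechin hexaacetate F7. One-pot deacetylation–benzylation (NaH, BnBr, DMF, slow addition of H2O, 0 °C) should give hexa-O-benzyl gallocatechin F8. NBS bromination of F8 as in step 6 then gives 10 directly.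

**Further compounds**
F1 | step 9 | (+)-dihydrorobinetin, (2R,3R)-3,7-dihydroxy-2-(3,4,5-trihydroxyphenyl)chroman-4-one | Oc1ccc2c(c1)O[C@H](c1cc(O)c(O)c(O)c1)[C@@H](O)C2=O
F2 | step 9 | leucorobinetinidin, (2R,3S,4R)-2-(3,4,5-trihydroxyphenyl)chromane-3,4,7-triol | Oc1ccc2c(c1)O[C@H](c1cc(O)c(O)c(O)c1)[C@@H](O)[C@@H]2O
F3 | step 8 | (E)-3-[3,4,5-tris(benzyloxy)phenyl]prop-2-enal | O=C/C=C/c1cc(OCc2ccccc2)c(OCc2ccccc2)c(OCc2ccccc2)c1
F4 | step 8 | (E)-3-[3,4,5-tris(benzyloxy)phenyl]-1-[(2R,3S)-3,5,7-tris(benzyloxy)-2-[3,4,5-tris(benzyloxy)phenyl]chroman-8-yl]prop-2-en-1-ol, both carbinol epimers | OC(/C=C/c1cc(OCc3ccccc3)c(OCc3ccccc3)c(OCc3ccccc3)c1)c1c(OCc3ccccc3)cc(OCc3ccccc3)c2c1O[C@H](c1cc(OCc3ccccc3)c(OCc3ccccc3)c(OCc3ccccc3)c1)[C@@H](OCc3ccccc3)C2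
F5 | step 8 | (E)-3-[3,4,5-tris(benzyloxy)phenyl]-1-[(2R,3S)-3,5,7-tris(benzyloxy)-2-[3,4,5-tris(benzyloxy)phenyl]chroman-8-yl]prop-2-en-1-one | O=C(/C=C/c1cc(OCc3ccccc3)c(OCc3ccccc3)c(OCc3ccccc3)c1)c1c(OCc3ccccc3)cc(OCc3ccccc3)c2c1O[C@H](c1cc(OCc3ccccc3)c(OCc3ccccc3)c(OCc3ccccc3)c1)[C@@H](OCc3ccccc3)C2
F6 | step 8 | [(2R,3S)-3-[3,4,5-tris(benzyloxy)phenyl]oxiran-2-yl][(2R,3S)-3,5,7-tris(benzyloxy)-2-[3,4,5-tris(benzyloxy)phenyl]chroman-8-yl]methanone | O=C([C@@H]1O[C@H]1c1cc(OCc3ccccc3)c(OCc3ccccc3)c(OCc3ccccc3)c1)c1c(OCc3ccccc3)cc(OCc3ccccc3)c2c1O[C@H](c1cc(OCc3ccccc3)c(OCc3ccccc3)c(OCc3ccccc3)c1)[C@@H](OCc3ccccc3)C2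
F7 | step 5 | (+)-gallocatechin hexaacetate | CC(=O)Oc1cc(OC(C)=O)c2c(c1)O[C@H](c1cc(OC(C)=O)c(OC(C)=O)c(OC(C)=O)c1)[C@@H](OC(C)=O)C2
F8 | step 5 | (2R,3S)-3,5,7-tris(benzyloxy)-2-[3,4,5-tris(benzyloxy)phenyl]chromane | c1c(OCc3ccccc3)cc(OCc3ccccc3)c2c1O[C@H](c1cc(OCc3ccccc3)c(OCc3ccccc3)c(OCc3ccccc3)c1)[C@@H](OCc3ccccc3)C2
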